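## Retrosynthetic overview

1. Numbering as in germacrane: C1=C10 is the Z-alkene, C4=C5 the E-alkene, C6 carries the lactone oxygen, C7 is the tertiary carbinol, C8 the free carbinol, C9 the angelate carbinol, C11=C13 the methylene and C12 the lactone carbonyl. The route rests on the vicinal trans C8/C9 diol of the ten-membered carbocycle, which lies between the quaternary C7 carbinol and the Z-alkene C1=C10.
2. Target 33 ⇐ triol 30 (angeloylation at O9) ⇐ diol 23 (diol masking, release of O7, α-methylenation of the lactone at C11).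
3. Diol 23 ⇐ dialdehyde 22 by reductive pinacol coupling C8–C9, which closes the ten-membered ring onto the preformed γ-lactone (second ring formed).
4. γ-Lactone 19 (first ring formed) ⇐ (Z)-allylic alcohol 16 by Sharpless epoxidation and anti opening of the epoxide at C6 by the C12 ester; 16 ⇐ dienal 11 + phosphonosuccinate 14 by Z-selective olefination.
5. Dienal 11 ⇐ geraniol (1) by cleavage of the terminal alkene and Still–Gennari olefination, which fixes the Z-alkene C1=C10 (allylic oxidation of the terminal methyl would give the E isomer).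

Key step: step 18

Remark: phosphonates 6 and 12 are taken as commercial reagents. Compounds 3, 4 and 14 are racemic and amine 27 is a mixture of C11 epimers; these centres are destroyed in steps 3, 10 and 22, so this has no consequence. The absolute configuration comes from the tartrate ligand in step 12.

## Route

Step 1
Reactants: 1 geraniol
Product: 2 geranyl tert-butyldimethylsilyl ether
Conditions: TBSCl, imidazole, DMF, 0 °C → rt
Reagents that add atoms: tert-butyldimethylsilyl chloride, CC(C)(C)[Si](C)(C)Cl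
Why: Silyl ether formation masks the primary allylic C6 hydroxyl against the peracid, base and hydride steps that follow and removes its directing effect on the neighbouring alkene.

Step 2
Reactants: 2 geranyl tert-butyldimethylsilyl ether
Product: 3 racemic 6,7-epoxygeranyl tert-butyldimethylsilyl ether
Conditions: mCPBA (1.0 equiv), CH2Cl2, −20 °C
Reagents that add atoms: 3-chloroperoxybenzoic acid, OOC(=O)c1cccc(Cl)c1
Why: Prilezhaev epoxidation should take place at the distal, more electron-rich trisubstituted alkene because the alkene next to the allylic C–O bond is inductively deactivated; the new stereocentre is racemic and is lost in step 3.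

Step 3
Reactants: 3 racemic 6,7-epoxygeranyl tert-butyldimethylsilyl ether
Product: 5 (4E)-6-[(tert-butyldimethylsilyl)oxy]-4-methylhex-4-enal, via racemic 6,7-diol 4 (not isolated)
Conditions: H5IO6, THF–Et2O, 0 °C
Reagents that add atoms: none
Why: Periodic acid opens the epoxide to the glycol and cleaves it (Malaprade glycol cleavage) to the C1 aldehyde and acetone under conditions that a primary silyl ether should survive.

Step 4
Reactants: 5 (4E)-6-[(tert-butyldimethylsilyl)oxy]-4-methylhex-4-enal; 6 ethyl 2-[bis(2,2,2-trifluoroethoxy)phosphoryl]propanoate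
Product: 7 ethyl (2Z,6E)-8-[(tert-butyldimethylsilyl)oxy]-2,6-dimethylocta-2,6-dienoate
Conditions: KN(SiMe3)2, 18-crown-6, THF, −78 °C
Reagents that add atoms: none
Why: In the Still–Gennari variant of the Horner–Wadsworth–Emmons olefination the electron-poor phosphonate eliminates from the kinetic adduct and should give the Z-trisubstituted enoate, which places C9 cis to C2 on the C1=C10 alkene.

Step 5
Reactants: 7 ethyl (2Z,6E)-8-[(tert-butyldimethylsilyl)oxy]-2,6-dimethylocta-2,6-dienoate
Product: 8 (2Z,6E)-8-[(tert-butyldimethylsilyl)oxy]-2,6-dimethylocta-2,6-dien-1-ol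
Conditions: iBu2AlH, CH2Cl2, −78 °C
Reagents that add atoms: none
Why: 1,2-Reduction of the conjugated ester by the aluminium hydride gives the allylic alcohol without touching the alkene geometry or the silyl ether.

Step 6
Reactants: 8 (2Z,6E)-8-[(tert-butyldimethylsilyl)oxy]-2,6-dimethylocta-2,6-dien-1-ol
Product: 9 tert-butyl{[(2Z,6E)-8-[(tert-butyldimethylsilyl)oxy]-2,6-dimethylocta-2,6-dien-1-yl]oxy}diphenylsilane
Conditions: TBDPSCl, imidazole, DMF, rt
Reagents that add atoms: tert-butyldiphenylsilyl chloride, CC(C)(C)[Si](Cl)(c1ccccc1)c1ccccc1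
Why: Silylation puts the bulkier and more acid-stable silyl ether on O9, so that the O6 silyl ether can be removed selectively in the next step.

Step 7
Reactants: 9 tert-butyl{[(2Z,6E)-8-[(tert-butyldimethylsilyl)oxy]-2,6-dimethylocta-2,6-dien-1-yl]oxy}diphenylsilane
Product: 10 (2E,6Z)-8-[(tert-butyldiphenylsilyl)oxy]-3,7-dimethylocta-2,6-dien-1-ol
Conditions: PPTS (cat.), MeOH, rt
Reagents that add atoms: none
Why: Acid-catalysed methanolysis cleaves the primary tert-butyldimethylsilyl ether much faster than the primary tert-butyldiphenylsilyl ether (selective desilylation).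

Step 8
Reactants: 10 (2E,6Z)-8-[(tert-butyldiphenylsilyl)oxy]-3,7-dimethylocta-2,6-dien-1-ol
Product: 11 (2E,6Z)-8-[(tert-butyldiphenylsilyl)oxy]-3,7-dimethylocta-2,6-dienal
Conditions: MnO2, CH2Cl2, rt
Reagents that add atoms: none
Why: Heterogeneous MnO2 oxidation of the allylic alcohol gives the enal (C6 aldehyde) under neutral conditions, so neither trisubstituted alkene should isomerise.

Step 9
Reactants: 12 methyl [bis(2,2,2-trifluoroethoxy)phosphoryl]acetate; 13 tert-butyl bromoacetate
Product: 14 racemic 4-tert-butyl 1-methyl 2-[bis(2,2,2-trifluoroethoxy)phosphoryl]butanedioate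
Conditions: NaH, THF, 0 °C → rt
Reagents that add atoms: none
Why: C-Alkylation (SN2) of the sodium phosphonoacetate carbanion with the α-bromo ester gives the phosphonosuccinate that carries C8 (methyl ester), C7, C11 and C12 (tert-butyl ester); its stereocentre is lost in step 10.

Step 10
Reactants: 11 (2E,6Z)-8-[(tert-butyldiphenylsilyl)oxy]-3,7-dimethylocta-2,6-dienal; 14 racemic 4-tert-butyl 1-methyl 2-[bis(2,2,2-trifluoroethoxy)phosphoryl]butanedioate
Product: 15 4-tert-butyl 1-methyl (2Z)-2-[(2E,6Z)-8-[(tert-butyldiphenylsilyl)oxy]-3,7-dimethylocta-2,6-dien-1-ylidene]butanedioate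
Conditions: KN(SiMe3)2, 18-crown-6, THF, −78 → −40 °C
Reagents that add atoms: none
Why: Still–Gennari olefination with the α-branched phosphonate should place the methyl ester carbon C8 cis to C5 on the new C6=C7 alkene (Z), which is the geometry that the epoxidation and inversion of steps 12 and 14 require.

Step 11
Reactants: 15 4-tert-butyl 1-methyl (2Z)-2-[(2E,6Z)-8-[(tert-butyldiphenylsilyl)oxy]-3,7-dimethylocta-2,6-dien-1-ylidene]butanedioate
Product: 16 tert-butyl (3Z,5E,9Z)-11-[(tert-butyldiphenylsilyl)oxy]-3-(hydroxymethyl)-6,10-dimethylundeca-3,5,9-trienoate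
Conditions: iBu2AlH (2.2 equiv), CH2Cl2, −78 °C
Reagents that add atoms: none
Why: Chemoselective hydride reduction converts the conjugated methyl ester to the allylic alcohol at −78 °C while the hindered tert-butyl ester is left, and so provides the hydroxyl that directs the epoxidation.

Step 12
Reactants: 16 tert-butyl (3Z,5E,9Z)-11-[(tert-butyldiphenylsilyl)oxy]-3-(hydroxymethyl)-6,10-dimethylundeca-3,5,9-trienoate
Product: 17 tert-butyl 2-[(2S,3R)-3-[(1E,5Z)-7-[(tert-butyldiphenylsilyl)oxy]-2,6-dimethylhepta-1,5-dien-1-yl]-2-(hydroxymethyl)oxiran-2-yl]acetate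
Conditions: Ti(OiPr)4 (0.2 equiv), L-(+)-diethyl tartrate (0.24 equiv), tBuOOH, 4 Å molecular sieves, CH2Cl2, −20 °C
Reagents that add atoms: tert-butyl hydroperoxide, CC(C)(C)OO
Why: In the Sharpless asymmetric epoxidation the titanium tartrate complex binds the allylic alcohol and delivers oxygen only to the C6=C7 alkene, and L-(+)-tartrate should give the (2S,3R)-epoxy alcohol, which sets C7 in its final configuration and C6 in the configuration that step 14 inverts.

Step 13
Reactants: 17 tert-butyl 2-[(2S,3R)-3-[(1E,5Z)-7-[(tert-butyldiphenylsilyl)oxy]-2,6-dimethylhepta-1,5-dien-1-yl]-2-(hydroxymethyl)oxiran-2-yl]acetate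
Product: 18 O8-tert-butyldimethylsilyl ether of epoxy alcohol 17
Conditions: TBSCl, imidazole, CH2Cl2, 0 °C
Reagents that add atoms: tert-butyldimethylsilyl chloride, CC(C)(C)[Si](C)(C)Cl
Why: Silylation of the primary hydroxyl keeps O8 from acting as an internal nucleophile or from taking over the lactone carbonyl in the acid step that follows.

Step 14
Reactants: 18 O8-tert-butyldimethylsilyl ether of epoxy alcohol 17
Product: 19 (4S,5S)-4-{[(tert-butyldimethylsilyl)oxy]methyl}-5-[(1E,5Z)-7-[(tert-butyldiphenylsilyl)oxy]-2,6-dimethylhepta-1,5-dien-1-yl]-4-hydroxyoxolan-2-one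
Conditions: BF3·OEt2 (0.2 equiv), CH2Cl2, −78 → −40 °C
Reagents that add atoms: none
Why: Lewis acid-catalysed opening of the β,γ-epoxy ester by its own ester carbonyl oxygen (5-endo epoxide-opening lactonisation with loss of isobutene) should occur at the allylic carbon C6 with inversion and give the γ-lactone in which C5 and C8 are cis, O7 staying on C7.

Step 15
Reactants: 19 (4S,5S)-4-{[(tert-butyldimethylsilyl)oxy]methyl}-5-[(1E,5Z)-7-[(tert-butyldiphenylsilyl)oxy]-2,6-dimethylhepta-1,5-dien-1-yl]-4-hydroxyoxolan-2-one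
Product: 20 O7-methoxymethyl ether of lactone 19
Conditions: MOMCl, iPr2NEt, Bu4NI (cat.), ClCH2CH2Cl, 50 °C
Reagents that add atoms: chloromethyl methyl ether, COCCl
Why: O-Alkylation of the hindered tertiary alcohol with the reactive α-chloro ether installs a small chelating acetal on O7 that withstands fluoride, oxidation and divalent samarium.

Step 16
Reactants: 20 O7-methoxymethyl ether of lactone 19
Product: 21 (4S,5S)-5-[(1E,5Z)-7-hydroxy-2,6-dimethylhepta-1,5-dien-1-yl]-4-(hydroxymethyl)-4-(methoxymethoxy)oxolan-2-one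
Conditions: HF·pyridine, pyridine, THF, 0 °C → rt
Reagents that add atoms: none
Why: Fluoride-driven desilylation removes both silyl ethers while the acetal and the lactone are stable, and the mildly acidic medium avoids base-induced acyl transfer from O6 to O8.

Step 17
Reactants: 21 (4S,5S)-5-[(1E,5Z)-7-hydroxy-2,6-dimethylhepta-1,5-dien-1-yl]-4-(hydroxymethyl)-4-(methoxymethoxy)oxolan-2-one
Product: 22 (2S,3R)-2-[(1E,5Z)-2,6-dimethyl-7-oxohepta-1,5-dien-1-yl]-3-(methoxymethoxy)-5-oxooxolane-3-carbaldehyde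
Conditions: Dess–Martin periodinane, pyridine, CH2Cl2, 0 °C
Reagents that add atoms: none
Why: Dess–Martin oxidation converts both primary alcohols to aldehydes under buffered conditions, so the Z-enal should not isomerise and the C8 aldehyde, which has no α-hydrogen, cannot epimerise; 22 is used at once.

Step 18
Reactants: 22 (2S,3R)-2-[(1E,5Z)-2,6-dimethyl-7-oxohepta-1,5-dien-1-yl]-3-(methoxymethoxy)-5-oxooxolane-3-carbaldehyde
Product: 23 (3aS,4S,5R,6Z,10E,11aS)-4,5-dihydroxy-3a-(methoxymethoxy)-6,10-dimethyl-3,3a,4,5,8,9-hexahydrocyclodeca[b]furan-2(11aH)-one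
Conditions: SmI2 (5 equiv), THF, −20 °C, 22 added by syringe pump to a final 0.002 M; then aq. NH4Cl
Reagents that add atoms: none
Why: Two single-electron transfers from divalent samarium give ketyls at C9 (the conjugated aldehyde is reduced most easily) and at C8 (activated by chelation of samarium between the aldehyde oxygen and the methoxymethoxy oxygen on C7), and the two carbonyl carbons join within a samarium-bridged bis-alkoxide to form the C8–C9 bond. The closest known reaction type is the intramolecular SmI2 pinacol coupling of dialdehydes to medium- and large-ring 1,2-diols, including couplings of α-alkoxy aldehydes. The ten-membered carbocycle closes by direct union of its two termini under high dilution, and the cis C5 and C8 arms on the lactone together with the two fixed trisubstituted alkenes hold these termini close. C8 should be set by the five-membered O7–Sm–O8 chelate, with C9 arriving along the tether from the C6 side of that chelate, and C9 by the O8–Sm–O9 bridge, which with an anti C7–C8–C9–C10 ring torsion gives the threo (trans) diol. The step needs coupling at the carbonyl carbons in preference to coupling through the enal β-carbon C1, and ring closure in preference to dimerisation; the oxophilic samarium template and slow addition are relied on for both, and without HMPA or a proton source the lactone, the acetal and the alkenes should not be reduced.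

Step 19
Reactants: 23 (3aS,4S,5R,6Z,10E,11aS)-4,5-dihydroxy-3a-(methoxymethoxy)-6,10-dimethyl-3,3a,4,5,8,9-hexahydrocyclodeca[b]furan-2(11aH)-one
Product: 24 O8,O9-bis(tert-butyldimethylsilyl) ether of diol 23
Conditions: TBSOTf, 2,6-lutidine, CH2Cl2, −78 → 0 °C
Reagents that add atoms: tert-butyldimethylsilyl trifluoromethanesulfonate, CC(C)(C)[Si](C)(C)OS(=O)(=O)C(F)(F)F
Why: Silylation with the silyl triflate protects both secondary hydroxyls, including the hindered one on C8, as ethers that tolerate the bromoborane and the amide base.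

Step 20
Reactants: 24 O8,O9-bis(tert-butyldimethylsilyl) ether of diol 23
Product: 26 O8,O9-bis(tert-butyldimethylsilyl) ether with free C7 hydroxyl, via bromomethyl ether 25 (not isolated)
Conditions: Me2BBr, CH2Cl2, −78 °C; then aq. NaHCO3
Reagents that add atoms: none
Why: Lewis acid-mediated acetal cleavage by the bromoborane removes the methoxymethyl group at −78 °C without affecting silyl ethers, lactone or alkenes, and freeing O7 here means that the lactone enolate of step 21 carries a β-alkoxide and not a β-leaving group.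

Step 21
Reactants: 26 O8,O9-bis(tert-butyldimethylsilyl) ether with free C7 hydroxyl
Product: 27 C11-(dimethylaminomethyl) lactone (mixture of C11 epimers)
Conditions: LiN(iPr)2 (2.5 equiv), THF, −78 °C; Me2N=CH2 iodide, −78 → 0 °C
Reagents that add atoms: N,N-dimethylmethyleneiminium iodide, C=[N+](C)C.[I-]
Why: Mannich reaction of the lithium alkoxide–lactone enolate dianion with Eschenmoser's salt aminomethylates C11, the β-oxido group suppressing β-elimination; the configuration at C11 is of no consequence.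

Step 22
Reactants: 27 C11-(dimethylaminomethyl) lactone (mixture of C11 epimers)
Product: 29 O8,O9-bis(tert-butyldimethylsilyl) α-methylene lactone, via trimethylammonium iodide 28 (not isolated)
Conditions: MeI, MeOH, rt; then DBU, CH2Cl2, rt
Reagents that add atoms: none
Why: N-Methylation (Menshutkin reaction) followed by base-induced β-elimination of trimethylamine (Hofmann-type elimination) gives the exocyclic C11=C13 methylene.

Step 23
Reactants: 29 O8,O9-bis(tert-butyldimethylsilyl) α-methylene lactone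
Product: 30 (3aS,4S,5R,6Z,10E,11aS)-3a,4,5-trihydroxy-6,10-dimethyl-3-methylidene-3,3a,4,5,8,9-hexahydrocyclodeca[b]furan-2(11aH)-one
Conditions: HF·pyridine, THF, 0 °C → rt
Reagents that add atoms: none
Why: Fluoride-driven desilylation under mildly acidic conditions frees O8 and O9 without conjugate addition to the α-methylene lactone.

Step 24
Reactants: 30 (3aS,4S,5R,6Z,10E,11aS)-3a,4,5-trihydroxy-6,10-dimethyl-3-methylidene-3,3a,4,5,8,9-hexahydrocyclodeca[b]furan-2(11aH)-one; 31 angelic acid
Product: 33 (3aS,4S,5R,6Z,10E,11aS)-3a,4-dihydroxy-6,10-dimethyl-3-methylidene-2-oxo-2,3,3a,4,5,8,9,11a-octahydrocyclodeca[b]furan-5-yl (2Z)-2-methylbut-2-enoate, via mixed anhydride 32 (not isolated)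
Conditions: 31, 2,4,6-Cl3C6H2COCl, Et3N, toluene, rt; then 30, toluene, 75 °C
Reagents that add atoms: none
Why: Yamaguchi-type mixed-anhydride esterification without a nucleophilic catalyst should transfer the angeloyl group without Z-to-E isomerisation, and the allylic C9 hydroxyl should react in preference to the C8 hydroxyl (shielded by the quaternary C7) and the tertiary C7 hydroxyl.

## Compound list

1 | geraniol | CC(C)=CCC/C(C)=C/CO | starting material
2 | geranyl tert-butyldimethylsilyl ether | CC(C)=CCC/C(C)=C/CO[Si](C)(C)C(C)(C)C | intermediate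
3 | racemic 6,7-epoxygeranyl tert-butyldimethylsilyl ether | CC1(C)OC1CC/C(C)=C/CO[Si](C)(C)C(C)(C)C | intermediate
4 | racemic (6E)-8-[(tert-butyldimethylsilyl)oxy]-2,6-dimethyloct-6-ene-2,3-diol (not isolated) | CC(C)(O)C(O)CC/C(C)=C/CO[Si](C)(C)C(C)(C)C | intermediate
5 | (4E)-6-[(tert-butyldimethylsilyl)oxy]-4-methylhex-4-enal | O=CCC/C(C)=C/CO[Si](C)(C)C(C)(C)C | intermediate
6 | ethyl 2-[bis(2,2,2-trifluoroethoxy)phosphoryl]propanoate | CCOC(=O)C(C)P(=O)(OCC(F)(F)F)OCC(F)(F)F | starting material
7 | ethyl (2Z,6E)-8-[(tert-butyldimethylsilyl)oxy]-2,6-dimethylocta-2,6-dienoate | CCOC(=O)/C(C)=C\CC/C(C)=C/CO[Si](C)(C)C(C)(C)C | intermediate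
8 | (2Z,6E)-8-[(tert-butyldimethylsilyl)oxy]-2,6-dimethylocta-2,6-dien-1-ol | OC/C(C)=C\CC/C(C)=C/CO[Si](C)(C)C(C)(C)C | intermediate
9 | tert-butyl{[(2Z,6E)-8-[(tert-butyldimethylsilyl)oxy]-2,6-dimethylocta-2,6-dien-1-yl]oxy}diphenylsilane | CC(C)(C)[Si](C)(C)OC/C=C(\C)CC/C=C(/C)CO[Si](C(C)(C)C)(c1ccccc1)c1ccccc1 | intermediate
10 | (2E,6Z)-8-[(tert-butyldiphenylsilyl)oxy]-3,7-dimethylocta-2,6-dien-1-ol | OC/C=C(\C)CC/C=C(/C)CO[Si](C(C)(C)C)(c1ccccc1)c1ccccc1 | intermediate
11 | (2E,6Z)-8-[(tert-butyldiphenylsilyl)oxy]-3,7-dimethylocta-2,6-dienal | O=C/C=C(\C)CC/C=C(/C)CO[Si](C(C)(C)C)(c1ccccc1)c1ccccc1 | intermediate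
12 | methyl [bis(2,2,2-trifluoroethoxy)phosphoryl]acetate | COC(=O)CP(=O)(OCC(F)(F)F)OCC(F)(F)F | starting material
13 | tert-butyl bromoacetate | CC(C)(C)OC(=O)CBr | starting material
14 | racemic 4-tert-butyl 1-methyl 2-[bis(2,2,2-trifluoroethoxy)phosphoryl]butanedioate | COC(=O)C(CC(=O)OC(C)(C)C)P(=O)(OCC(F)(F)F)OCC(F)(F)F | intermediate
15 | 4-tert-butyl 1-methyl (2Z)-2-[(2E,6Z)-8-[(tert-butyldiphenylsilyl)oxy]-3,7-dimethylocta-2,6-dien-1-ylidene]butanedioate | COC(=O)/C(CC(=O)OC(C)(C)C)=C\C=C(/C)CC/C=C(/C)CO[Si](C(C)(C)C)(c1ccccc1)c1ccccc1 | intermediate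
16 | tert-butyl (3Z,5E,9Z)-11-[(tert-butyldiphenylsilyl)oxy]-3-(hydroxymethyl)-6,10-dimethylundeca-3,5,9-trienoate | OC/C(CC(=O)OC(C)(C)C)=C\C=C(/C)CC/C=C(/C)CO[Si](C(C)(C)C)(c1ccccc1)c1ccccc1 | intermediate
17 | tert-butyl 2-[(2S,3R)-3-[(1E,5Z)-7-[(tert-butyldiphenylsilyl)oxy]-2,6-dimethylhepta-1,5-dien-1-yl]-2-(hydroxymethyl)oxiran-2-yl]acetate | CC(C)(C)OC(=O)C[C@@]1(CO)O[C@@H]1/C=C(\C)CC/C=C(/C)CO[Si](C(C)(C)C)(c1ccccc1)c1ccccc1 | intermediate
18 | O8-tert-butyldimethylsilyl ether of epoxy alcohol 17, (2S,3R) | CC(C)(C)OC(=O)C[C@@]1(CO[Si](C)(C)C(C)(C)C)O[C@@H]1/C=C(\C)CC/C=C(/C)CO[Si](C(C)(C)C)(c1ccccc1)c1ccccc1 | intermediate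
19 | (4S,5S)-4-{[(tert-butyldimethylsilyl)oxy]methyl}-5-[(1E,5Z)-7-[(tert-butyldiphenylsilyl)oxy]-2,6-dimethylhepta-1,5-dien-1-yl]-4-hydroxyoxolan-2-one | O=C1O[C@@H](/C=C(\C)CC/C=C(/C)CO[Si](C(C)(C)C)(c2ccccc2)c2ccccc2)[C@@](O)(CO[Si](C)(C)C(C)(C)C)C1 | intermediate
20 | O7-methoxymethyl ether of lactone 19, (4S,5S) | O=C1O[C@@H](/C=C(\C)CC/C=C(/C)CO[Si](C(C)(C)C)(c2ccccc2)c2ccccc2)[C@@](OCOC)(CO[Si](C)(C)C(C)(C)C)C1 | intermediate
21 | (4S,5S)-5-[(1E,5Z)-7-hydroxy-2,6-dimethylhepta-1,5-dien-1-yl]-4-(hydroxymethyl)-4-(methoxymethoxy)oxolan-2-one | O=C1O[C@@H](/C=C(\C)CC/C=C(/C)CO)[C@@](OCOC)(CO)C1 | intermediate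
22 | (2S,3R)-2-[(1E,5Z)-2,6-dimethyl-7-oxohepta-1,5-dien-1-yl]-3-(methoxymethoxy)-5-oxooxolane-3-carbaldehyde | O=C1O[C@@H](/C=C(\C)CC/C=C(/C)C=O)[C@@](OCOC)(C=O)C1 | intermediate
23 | (3aS,4S,5R,6Z,10E,11aS)-4,5-dihydroxy-3a-(methoxymethoxy)-6,10-dimethyl-3,3a,4,5,8,9-hexahydrocyclodeca[b]furan-2(11aH)-one | C1C(=O)O[C@H]2/C=C(\C)CC/C=C(/C)[C@@H](O)[C@H](O)[C@@]12OCOC | intermediate
24 | O8,O9-bis(tert-butyldimethylsilyl) ether of diol 23 | C1C(=O)O[C@H]2/C=C(\C)CC/C=C(/C)[C@@H](O[Si](C)(C)C(C)(C)C)[C@H](O[Si](C)(C)C(C)(C)C)[C@@]12OCOC | intermediate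
25 | O7-bromomethyl ether derived from 24 (not isolated) | C1C(=O)O[C@H]2/C=C(\C)CC/C=C(/C)[C@@H](O[Si](C)(C)C(C)(C)C)[C@H](O[Si](C)(C)C(C)(C)C)[C@@]12OCBr | intermediate
26 | O8,O9-bis(tert-butyldimethylsilyl) ether with free C7 hydroxyl | C1C(=O)O[C@H]2/C=C(\C)CC/C=C(/C)[C@@H](O[Si](C)(C)C(C)(C)C)[C@H](O[Si](C)(C)C(C)(C)C)[C@@]12O | intermediate
27 | C11-(dimethylaminomethyl) lactone, mixture of C11 epimers | CN(C)CC1C(=O)O[C@H]2/C=C(\C)CC/C=C(/C)[C@@H](O[Si](C)(C)C(C)(C)C)[C@H](O[Si](C)(C)C(C)(C)C)[C@@]12O | intermediate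
28 | C11-(trimethylammoniomethyl) lactone iodide (not isolated) | C[N+](C)(C)CC1C(=O)O[C@H]2/C=C(\C)CC/C=C(/C)[C@@H](O[Si](C)(C)C(C)(C)C)[C@H](O[Si](C)(C)C(C)(C)C)[C@@]12O.[I-] | intermediate
29 | O8,O9-bis(tert-butyldimethylsilyl) α-methylene lactone | C=C1C(=O)O[C@H]2/C=C(\C)CC/C=C(/C)[C@@H](O[Si](C)(C)C(C)(C)C)[C@H](O[Si](C)(C)C(C)(C)C)[C@@]12O | intermediate
30 | (3aS,4S,5R,6Z,10E,11aS)-3a,4,5-trihydroxy-6,10-dimethyl-3-methylidene-3,3a,4,5,8,9-hexahydrocyclodeca[b]furan-2(11aH)-one | C=C1C(=O)O[C@H]2/C=C(\C)CC/C=C(/C)[C@@H](O)[C@H](O)[C@@]12O | intermediate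
31 | angelic acid, (2Z)-2-methylbut-2-enoic acid | C/C=C(/C)C(=O)O | starting material
32 | angelic 2,4,6-trichlorobenzoic anhydride (not isolated) | C/C=C(/C)C(=O)OC(=O)c1c(Cl)cc(Cl)cc1Cl | intermediate
33 | CNP0303917.1, (3aS,4S,5R,6Z,10E,11aS)-3a,4-dihydroxy-6,10-dimethyl-3-methylidene-2-oxo-2,3,3a,4,5,8,9,11a-octahydrocyclodeca[b]furan-5-yl (2Z)-2-methylbut-2-enoate | C=C1C(=O)O[C@H]2/C=C(\C)CC/C=C(/C)[C@@H](OC(=O)/C(C)=C\C)[C@H](O)[C@@]12O | target

## Step count and risks

Total step count: 24. Longest linear sequence: 23 steps (steps 1–8 and 10–24; step 9 prepares the phosphonate off the main line).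

Steps most likely to fail:

1. Step 18. The coupling may close the ring with C9 presenting its other face, because the facial sense at C9 rests only on the conformation of the forming ten-membered ring; the C8 centre is better secured by the chelate and the tether. The fallback sets out from 22 and no longer asks the coupling to set C9. The same reduction is run, and the diol with the C9 hydroxyl on the wrong face, the (9S) erythro diol F1, is carried on. A Mitsunobu reaction (4-nitrobenzoic acid, PPh3, diisopropyl azodicarboxylate, toluene, 0 °C) should esterify the allylic C9 hydroxyl with inversion, the C8 hydroxyl next to the quaternary carbon being left, to give the (9R) 4-nitrobenzoate F2. Mild methanolysis (K2CO3, MeOH, 0 °C) should then release diol 23, where the main route is rejoined.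

2. Step 14. The allylic C6–O bond of the epoxide may ionise to a delocalised cation before the ester carbonyl attacks, which would erode the inversion at C6 or allow capture at C4. The fallback sets out from epoxy alcohol 17 and opens the epoxide with an external nucleophile under titanium control. With Ti(OiPr)4 and benzoic acid in CH2Cl2 at rt, the titanium-bound 2,3-epoxy alcohol should be attacked at C6 with inversion to give the C6 benzoate diol F3. Silylation of the primary hydroxyl (TBSCl, imidazole) gives the silyl ether F4. K2CO3 in MeOH should then remove the benzoate, and the freed C6 alkoxide should close onto the tert-butyl ester to give lactone 19, where the main route is rejoined.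

3. Step 24. The activated angeloyl donor may isomerise to the tigloyl (E) isomer at the temperature needed for the hindered alcohol, or the acyl group may go to or migrate to O8. The fallback sets out from triol 30 and builds the Z-alkene on the ester after acylation. Coupling of 30 with 2-[bis(2,2,2-trifluoroethoxy)phosphoryl]propanoic acid (DCC, DMAP cat., CH2Cl2, 0 °C) should give the C9 phosphonopropanoate F5 under mild conditions. Still–Gennari olefination of F5 with acetaldehyde (KN(SiMe3)2, 1 equiv, 18-crown-6, THF, −78 °C; the phosphonate C–H is far more acidic than the hydroxyls) should give the Z-configured 2-methylbut-2-enoate, that is target 33.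

Further compounds
F1 | step 18 | (3aS,4S,5S,6Z,10E,11aS)-4,5-dihydroxy-3a-(methoxymethoxy)-6,10-dimethyl-3,3a,4,5,8,9-hexahydrocyclodeca[b]furan-2(11aH)-one, the C9 epimer of 23 | C1C(=O)O[C@H]2/C=C(\C)CC/C=C(/C)[C@H](O)[C@H](O)[C@@]12OCOC
F2 | step 18 | C9 4-nitrobenzoate of diol 23, (9R) | C1C(=O)O[C@H]2/C=C(\C)CC/C=C(/C)[C@@H](OC(=O)c3ccc(cc3)[N+](=O)[O-])[C@H](O)[C@@]12OCOC
F3 | step 14 | tert-butyl (3S,4S,5E,9Z)-4-(benzoyloxy)-11-[(tert-butyldiphenylsilyl)oxy]-3-hydroxy-3-(hydroxymethyl)-6,10-dimethylundeca-5,9-dienoate | CC(C)(C)OC(=O)C[C@](O)(CO)[C@@H](OC(=O)c1ccccc1)/C=C(\C)CC/C=C(/C)CO[Si](C(C)(C)C)(c1ccccc1)c1ccccc1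
F4 | step 14 | tert-butyl (3S,4S,5E,9Z)-4-(benzoyloxy)-3-{[(tert-butyldimethylsilyl)oxy]methyl}-11-[(tert-butyldiphenylsilyl)oxy]-3-hydroxy-6,10-dimethylundeca-5,9-dienoate | CC(C)(C)OC(=O)C[C@](O)(CO[Si](C)(C)C(C)(C)C)[C@@H](OC(=O)c1ccccc1)/C=C(\C)CC/C=C(/C)CO[Si](C(C)(C)C)(c1ccccc1)c1ccccc1
F5 | step 24 | C9 2-[bis(2,2,2-trifluoroethoxy)phosphoryl]propanoate of triol 30 | C=C1C(=O)O[C@H]2/C=C(\C)CC/C=C(/C)[C@@H](OC(=O)C(C)P(=O)(OCC(F)(F)F)OCC(F)(F)F)[C@H](O)[C@@]12O
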